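**Plan**
- Numbering (seco-labdane): ring C1–C5/C10 with the gem-dimethyl at C4; 3-oxobutyl C6–C8 on C5; methyl and ketone C9 on C10; chain C11–C15 with the C13 methyl and the glyceride on C15.
- Cuts, in retrosynthetic order: acetate and C15–O ester (glycerol unit from (S)-solketal), C6=C7 (acetonyl Wittig), C9–C11 (alkyllithium on a lactone), then the ring bonds C4–C5 and C10–C1.
- Enabling feature: C10 and C5, with C9 and C6 cis, are the α- and β-carbons of a 3-methylbutenolide (carbonyl C9, acetal carbon C6); the four-carbon unit C4–C3–C2–C1 is annulated onto this alkene.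
- Forward: chiral 5-menthyloxy-3-methylbutenolide, then the annulation that closes the only carbocycle cis-fused to the lactone, then the C11–C15 chain at C9 with release of the C6 aldehyde, then C6–C8, C15 acid and glyceride.
- Stereochemistry: C5 from radical addition anti to the acetal substituent on C6 (acetal epimer resolved with (+)-menthol), C10 from the enforced cis ring fusion, C13 from methyl hydrogen (R)-3-methylglutarate, the glycerol centre from (S)-solketal.

Key step: step 6

Remark 1: radicals add to 5-alkoxyfuran-2(5H)-ones anti to the alkoxy group, so the (5S) acetal is the epimer that leads to (5S,10R); (+)-menthol is taken so that this acetal is the mirror image of the well-studied (5R)-(−)-menthyloxy series, the menthyl group serving only as a resolving handle.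
Remark 2: the tertiary radical is drawn from a cesium alkyl oxalate, because a 5-chloro-2,2-dimethylpentanoate salt would close to the δ-lactone in a dipolar aprotic solvent and the free acid would protonate the enolate.

**Route**

Step 1
Reactants: 1 3-methylfuran-2(5H)-one
Product: 2 5-bromo-3-methylfuran-2(5H)-one (racemic)
Conditions: NBS, AIBN (cat.), PhCF3, 85 °C
Reagents that add atoms: N-bromosuccinimide, O=C1CCC(=O)N1Br
Why: Wohl–Ziegler bromination takes the γ-hydrogen, which is both allylic and next to the ring oxygen, and the racemic bromide is the usual electrophile for joining this butenolide to alcohols.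

Step 2
Reactants: 2 5-bromo-3-methylfuran-2(5H)-one + 3 (+)-menthol
Product: 4 (5S)-3-methyl-5-{[(1S,2R,5S)-2-isopropyl-5-methylcyclohexyl]oxy}furan-2(5H)-one
Conditions: 3 (1.2 equiv), Ag2CO3, 4 Å MS, CH2Cl2, rt, dark; crystallisation of the (5S) epimer (hexane); mother liquor re-equilibrated with CSA (cat.) and recycled
Reagents that add atoms: none
Why: Silver-assisted substitution of the α-bromo ether (Koenigs–Knorr type) gives both acetal epimers, which are diastereomers because of the menthyl group, so the (5S) acetal should be obtainable by crystallisation (chromatography otherwise) while the (5R) epimer is returned to the mixture by acid-catalysed acetal epimerisation.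

Step 3
Reactants: 5 5-chloropentan-2-one
Product: 6 5-chloro-2-methylpentan-2-ol
Conditions: MeMgBr, Et2O, −20 → 0 °C; then H2O, 0 °C
Reagents that add atoms: methylmagnesium bromide, C[Mg]Br
Why: Grignard addition to the methyl ketone is far faster than any reaction at the primary chloride, and keeping the mixture cold prevents the alkoxide from closing to a tetrahydrofuran.

Step 4
Reactants: 6 5-chloro-2-methylpentan-2-ol
Product: 7 5-chloro-2-methylpentan-2-yl methyl oxalate
Conditions: ClC(O)CO2Me, Et3N, DMAP (cat.), CH2Cl2, 0 °C → rt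
Reagents that add atoms: methyl chlorooxoacetate, COC(=O)C(=O)Cl
Why: DMAP-catalysed acylation of the tertiary alcohol with the reactive oxalyl monochloride gives the mixed oxalate (nucleophilic catalysis).

Step 5
Reactants: 7 5-chloro-2-methylpentan-2-yl methyl oxalate
Product: 8 cesium 2-[(5-chloro-2-methylpentan-2-yl)oxy]-2-oxoacetate
Conditions: CsOH·H2O (1.0 equiv), THF/H2O, rt, short; evaporate and dry in vacuo
Reagents that add atoms: cesium hydroxide, [Cs+].[OH-]
Why: Saponification with one equivalent of hydroxide cleaves only the unhindered methyl ester of the mixed oxalate and should give the storable cesium salt, the tertiary ester and the primary chloride being left alone.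

Step 6
Reactants: 4 (5S)-3-methyl-5-{[(1S,2R,5S)-2-isopropyl-5-methylcyclohexyl]oxy}furan-2(5H)-one + 8 cesium 2-[(5-chloro-2-methylpentan-2-yl)oxy]-2-oxoacetate
Product: 10 (3S,3aS,7aR)-4,4,7a-trimethyl-3-{[(1S,2R,5S)-2-isopropyl-5-methylcyclohexyl]oxy}hexahydro-2-benzofuran-1(3H)-one, via cesium lactone enolate 9 (not isolated)
Conditions: 8 (1.5 equiv), Ir[dF(CF3)ppy]2(dtbbpy)PF6 (1 mol %), 4 Å MS, dry degassed DME/DMF 3:1 (no added water), blue LEDs, 60 °C
Reagents that add atoms: none
Why: Proposed new method: the excited trivalent iridium photocatalyst oxidises the oxalate carboxylate, two CO2 are lost and the nucleophilic tertiary C4 radical adds to the β-carbon C5 of the butenolide, after which divalent iridium reduces the tertiary α-lactone radical to the cesium enolate 9, which displaces the primary chloride at C1, so that the cycle is redox-neutral and consumes no proton. The closest known reactions are the redox-neutral coupling of tertiary cesium oxalates with butenolides, in which the enolate is simply protonated by added water, and photoredox radical addition–polar cyclisation cascades in which a carbanion displaces a tethered halide; new here is that the halide sits on the radical partner and that a six-membered ring with a quaternary centre is closed. The cyclohexane closes by 6-exo-tet C-alkylation of the enolate, whose double bond lies outside the new ring. C5 is set by addition anti to the menthyloxy group on C6, and C10 by the γ-lactone, which lets the tether on C5 reach only the same face of the enolate, so that the rings must be cis-fused. The step needs β-regioselectivity (nucleophilic radical, electron-poor alkene), face selectivity (the C6 acetal substituent) and an enolate that alkylates before it is protonated (dry medium, no acidic partner); the oxalate half-ester secures the last point because its weakly nucleophilic carboxylate cannot close onto the chloride.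

Step 7
Reactants: 11 methyl hydrogen (R)-3-methylglutarate
Product: 12 methyl (3R)-5-hydroxy-3-methylpentanoate
Conditions: BH3·SMe2, THF, −10 °C → rt; MeOH quench; used crude
Reagents that add atoms: none
Why: Borane reduces the free carboxylic acid much faster than the methyl ester (chemoselective acid reduction), so the acid carbon becomes C11 and the stereocentre is not touched.

Step 8
Reactants: 12 methyl (3R)-5-hydroxy-3-methylpentanoate
Product: 13 methyl (3S)-5-iodo-3-methylpentanoate
Conditions: I2, PPh3, imidazole, CH2Cl2, 0 °C → rt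
Reagents that add atoms: iodine, II
Why: Appel-type iodination converts the primary alcohol by SN2 displacement, and doing it at once forestalls lactonisation of the hydroxy ester.

Step 9
Reactants: 13 methyl (3S)-5-iodo-3-methylpentanoate
Product: 14 (3S)-5-iodo-3-methylpentan-1-ol
Conditions: i-Bu2AlH (2.2 equiv), CH2Cl2, −78 → 0 °C; aq. KNaC4H4O6
Reagents that add atoms: none
Why: Hydride reduction with i-Bu2AlH takes the ester to the primary alcohol at low temperature without touching the primary iodide.

Step 10
Reactants: 14 (3S)-5-iodo-3-methylpentan-1-ol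
Product: 15 {[(3S)-5-iodo-3-methylpentyl]oxy}methylbenzene
Conditions: BnOC(=NH)CCl3, TfOH (cat.), CH2Cl2/cyclohexane, 0 °C → rt
Reagents that add atoms: benzyl 2,2,2-trichloroacetimidate, ClC(Cl)(Cl)C(=N)OCc1ccccc1
Why: Acid-catalysed benzylation with the trichloroacetimidate avoids the alkoxide, which would close onto the iodide to give a tetrahydropyran.

Step 11
Reactants: 10 (3S,3aS,7aR)-4,4,7a-trimethyl-3-{[(1S,2R,5S)-2-isopropyl-5-methylcyclohexyl]oxy}hexahydro-2-benzofuran-1(3H)-one + 15 {[(3S)-5-iodo-3-methylpentyl]oxy}methylbenzene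
Product: 19 (1S,2R)-2-[(4R)-6-(benzyloxy)-4-methylhexanoyl]-2,6,6-trimethylcyclohexane-1-carbaldehyde, via alkyllithium 16 (not isolated), via lithium hemiketal alkoxide 17 (not isolated), via lactol 18 (not isolated)
Conditions: 15 (1.15 equiv), t-BuLi (2.3 equiv), Et2O/pentane, −78 °C; add 10 in THF, −78 °C; then 1 M aq. HCl, THF, −78 → 20 °C; product used without delay
Reagents that add atoms: none
Why: Lithium–iodine exchange gives the primary alkyllithium, which should add once to the non-enolisable lactone carbonyl because the tetrahedral lithium alkoxide persists in the cold, and acid then opens the hemiketal to the C9 ketone while the released hemiacetal loses menthol to give the C6 aldehyde (organolithium mono-addition to a lactone followed by acetal hydrolysis).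

Step 12
Reactants: 19 (1S,2R)-2-[(4R)-6-(benzyloxy)-4-methylhexanoyl]-2,6,6-trimethylcyclohexane-1-carbaldehyde
Product: 20 (3E)-4-{(1S,2R)-2-[(4R)-6-(benzyloxy)-4-methylhexanoyl]-2,6,6-trimethylcyclohexyl}but-3-en-2-one
Conditions: Ph3P=CHC(O)CH3 (2 equiv), toluene, 90 °C
Reagents that add atoms: 1-(triphenylphosphoranylidene)propan-2-one, CC(=O)C=P(c1ccccc1)(c1ccccc1)c1ccccc1
Why: Wittig olefination with the stabilised acetonyl ylide attacks only the aldehyde, since the C9 ketone is shielded by the quaternary C10, and should give the E-enone under nearly neutral conditions that spare the C5 centre.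

Step 13
Reactants: 20 (3E)-4-{(1S,2R)-2-[(4R)-6-(benzyloxy)-4-methylhexanoyl]-2,6,6-trimethylcyclohexyl}but-3-en-2-one
Product: 22 (4R)-6-hydroxy-4-methyl-1-[(1R,2S)-1,3,3-trimethyl-2-(3-oxobutyl)cyclohexyl]hexan-1-one, via saturated benzyl ether 21 (not isolated)
Conditions: H2 (1 atm), 10% Pd/C, EtOAc/EtOH, rt
Reagents that add atoms: none
Why: Heterogeneous hydrogenation saturates the enone C=C and then hydrogenolyses the benzyl ether in one operation, leaving both ketones.

Step 14
Reactants: 22 (4R)-6-hydroxy-4-methyl-1-[(1R,2S)-1,3,3-trimethyl-2-(3-oxobutyl)cyclohexyl]hexan-1-one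
Product: 24 (3R)-3-methyl-6-oxo-6-[(1R,2S)-1,3,3-trimethyl-2-(3-oxobutyl)cyclohexyl]hexanoic acid, via aldehyde 23 (not isolated)
Conditions: TEMPO (0.2 equiv), PhI(OAc)2 (2.2 equiv), MeCN/H2O 1:1, rt
Reagents that add atoms: water, O
Why: Oxoammonium (TEMPO) oxidation in aqueous acetonitrile takes the primary alcohol through the aldehyde to the acid, and no stereocentre of the molecule is enolisable at this stage.

Step 15
Reactants: 24 (3R)-3-methyl-6-oxo-6-[(1R,2S)-1,3,3-trimethyl-2-(3-oxobutyl)cyclohexyl]hexanoic acid + 25 (S)-solketal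
Product: 26 [(4R)-2,2-dimethyl-1,3-dioxolan-4-yl]methyl (3R)-3-methyl-6-oxo-6-[(1R,2S)-1,3,3-trimethyl-2-(3-oxobutyl)cyclohexyl]hexanoate
Conditions: 25 (1.2 equiv), EDC·HCl, DMAP (cat.), CH2Cl2, 0 °C → rt
Reagents that add atoms: none
Why: Steglich esterification joins the unhindered acid to the primary alcohol of solketal without involving the dioxolane stereocentre.

Step 16
Reactants: 26 [(4R)-2,2-dimethyl-1,3-dioxolan-4-yl]methyl (3R)-3-methyl-6-oxo-6-[(1R,2S)-1,3,3-trimethyl-2-(3-oxobutyl)cyclohexyl]hexanoate
Product: 27 (2R)-2,3-dihydroxypropyl (3R)-3-methyl-6-oxo-6-[(1R,2S)-1,3,3-trimethyl-2-(3-oxobutyl)cyclohexyl]hexanoate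
Conditions: 1 M aq. HCl/THF 1:4, 0 °C → rt; neutral work-up, used at once
Reagents that add atoms: none
Why: Dilute-acid hydrolysis of the isopropylidene acetal frees the diol, and the mild, base-free handling is meant to keep acyl migration, which would scramble the glycerol centre, to a minimum.

Step 17
Reactants: 27 (2R)-2,3-dihydroxypropyl (3R)-3-methyl-6-oxo-6-[(1R,2S)-1,3,3-trimethyl-2-(3-oxobutyl)cyclohexyl]hexanoate
Product: 28 (2R)-3-(acetyloxy)-2-hydroxypropyl (3R)-3-methyl-6-oxo-6-[(1R,2S)-1,3,3-trimethyl-2-(3-oxobutyl)cyclohexyl]hexanoate (target)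
Conditions: AcCl (1.1 equiv), 2,4,6-collidine, CH2Cl2, −78 °C
Reagents that add atoms: acetyl chloride, CC(=O)Cl
Why: Sterically controlled acylation with acetyl chloride and a hindered pyridine base at low temperature should acetylate the primary hydroxyl in preference to the secondary one and give the 1,3-diacylglycerol.

**Compound list**

1 | 3-methylfuran-2(5H)-one | CC1=CCOC1=O | starting material
2 | 5-bromo-3-methylfuran-2(5H)-one (racemic) | CC1=CC(Br)OC1=O | intermediate
3 | (+)-menthol, (1S,2R,5S)-2-isopropyl-5-methylcyclohexan-1-ol | C[C@H]1CC[C@@H]([C@H](C1)O)C(C)C | starting material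
4 | (5S)-3-methyl-5-{[(1S,2R,5S)-2-isopropyl-5-methylcyclohexyl]oxy}furan-2(5H)-one | CC1=C[C@@H](O[C@H]2C[C@@H](C)CC[C@@H]2C(C)C)OC1=O | intermediate
5 | 5-chloropentan-2-one | CC(=O)CCCCl | starting material
6 | 5-chloro-2-methylpentan-2-ol | CC(C)(O)CCCCl | intermediate
7 | 5-chloro-2-methylpentan-2-yl methyl oxalate | COC(=O)C(=O)OC(C)(C)CCCCl | intermediate
8 | cesium 2-[(5-chloro-2-methylpentan-2-yl)oxy]-2-oxoacetate | [Cs+].[O-]C(=O)C(=O)OC(C)(C)CCCCl | intermediate
9 | cesium enolate of (4R,5S)-4-(5-chloro-2-methylpentan-2-yl)-3-methyl-5-(menthyloxy)dihydrofuran-2(3H)-one | [Cs+].[O-]C1=C(C)[C@H](C(C)(C)CCCCl)[C@@H](O[C@H]2C[C@@H](C)CC[C@@H]2C(C)C)O1 | intermediate (not isolated)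
10 | (3S,3aS,7aR)-4,4,7a-trimethyl-3-{[(1S,2R,5S)-2-isopropyl-5-methylcyclohexyl]oxy}hexahydro-2-benzofuran-1(3H)-one (cis-fused) | O=C1O[C@H](O[C@H]2C[C@@H](C)CC[C@@H]2C(C)C)[C@H]3C(C)(C)CCC[C@]31C | intermediate
11 | methyl hydrogen (R)-3-methylglutarate | OC(=O)C[C@@H](C)CC(=O)OC | starting material
12 | methyl (3R)-5-hydroxy-3-methylpentanoate | OCC[C@@H](C)CC(=O)OC | intermediate
13 | methyl (3S)-5-iodo-3-methylpentanoate | ICC[C@@H](C)CC(=O)OC | intermediate
14 | (3S)-5-iodo-3-methylpentan-1-ol | ICC[C@@H](C)CCO | intermediate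
15 | {[(3S)-5-iodo-3-methylpentyl]oxy}methylbenzene | ICC[C@@H](C)CCOCc1ccccc1 | intermediate
16 | [(3R)-5-(benzyloxy)-3-methylpentyl]lithium | [Li]CC[C@@H](C)CCOCc1ccccc1 | intermediate (not isolated)
17 | lithium alkoxide of the C9 hemiketal (tetrahedral adduct of 16 and 10, mixture at C9) | [Li+].[O-]C1(CC[C@@H](C)CCOCc2ccccc2)O[C@H](O[C@H]2C[C@@H](C)CC[C@@H]2C(C)C)[C@H]3C(C)(C)CCC[C@]31C | intermediate (not isolated)
18 | C9 lactol, 1-[(3R)-5-(benzyloxy)-3-methylpentyl]-3-(menthyloxy)-4,4,7a-trimethyloctahydro-2-benzofuran-1-ol | OC1(CC[C@@H](C)CCOCc2ccccc2)O[C@H](O[C@H]2C[C@@H](C)CC[C@@H]2C(C)C)[C@H]3C(C)(C)CCC[C@]31C | intermediate (not isolated)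
19 | (1S,2R)-2-[(4R)-6-(benzyloxy)-4-methylhexanoyl]-2,6,6-trimethylcyclohexane-1-carbaldehyde | O=C[C@H]1C(C)(C)CCC[C@@]1(C)C(=O)CC[C@@H](C)CCOCc1ccccc1 | intermediate
20 | (3E)-4-{(1S,2R)-2-[(4R)-6-(benzyloxy)-4-methylhexanoyl]-2,6,6-trimethylcyclohexyl}but-3-en-2-one | CC(=O)/C=C/[C@H]1C(C)(C)CCC[C@@]1(C)C(=O)CC[C@@H](C)CCOCc1ccccc1 | intermediate
21 | (4R)-6-(benzyloxy)-4-methyl-1-[(1R,2S)-1,3,3-trimethyl-2-(3-oxobutyl)cyclohexyl]hexan-1-one | CC(=O)CC[C@H]1C(C)(C)CCC[C@@]1(C)C(=O)CC[C@@H](C)CCOCc1ccccc1 | intermediate (not isolated)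
22 | (4R)-6-hydroxy-4-methyl-1-[(1R,2S)-1,3,3-trimethyl-2-(3-oxobutyl)cyclohexyl]hexan-1-one | CC(=O)CC[C@H]1C(C)(C)CCC[C@@]1(C)C(=O)CC[C@@H](C)CCO | intermediate
23 | (3R)-3-methyl-6-oxo-6-[(1R,2S)-1,3,3-trimethyl-2-(3-oxobutyl)cyclohexyl]hexanal | CC(=O)CC[C@H]1C(C)(C)CCC[C@@]1(C)C(=O)CC[C@@H](C)CC=O | intermediate (not isolated)
24 | (3R)-3-methyl-6-oxo-6-[(1R,2S)-1,3,3-trimethyl-2-(3-oxobutyl)cyclohexyl]hexanoic acid | CC(=O)CC[C@H]1C(C)(C)CCC[C@@]1(C)C(=O)CC[C@@H](C)CC(=O)O | intermediate
25 | (S)-solketal, [(4S)-2,2-dimethyl-1,3-dioxolan-4-yl]methanol | CC1(C)OC[C@H](CO)O1 | starting material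
26 | [(4R)-2,2-dimethyl-1,3-dioxolan-4-yl]methyl (3R)-3-methyl-6-oxo-6-[(1R,2S)-1,3,3-trimethyl-2-(3-oxobutyl)cyclohexyl]hexanoate | CC(=O)CC[C@H]1C(C)(C)CCC[C@@]1(C)C(=O)CC[C@@H](C)CC(=O)OC[C@H]2COC(C)(C)O2 | intermediate
27 | (2R)-2,3-dihydroxypropyl (3R)-3-methyl-6-oxo-6-[(1R,2S)-1,3,3-trimethyl-2-(3-oxobutyl)cyclohexyl]hexanoate | CC(=O)CC[C@H]1C(C)(C)CCC[C@@]1(C)C(=O)CC[C@@H](C)CC(=O)OC[C@H](O)CO | intermediate
28 | (2R)-3-(acetyloxy)-2-hydroxypropyl (3R)-3-methyl-6-oxo-6-[(1R,2S)-1,3,3-trimethyl-2-(3-oxobutyl)cyclohexyl]hexanoate | CC(=O)CC[C@H]1C(C)(C)CCC[C@@]1(C)C(=O)CC[C@@H](C)CC(=O)OC[C@H](O)COC(C)=O | target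

**Step count and risks**

Total: 17 steps. Longest linear sequence: 11 steps (from 5 through steps 3–6 and 11–17; the branch from 11 through steps 7–17 is equally long).

Most likely to fail:

Step 6. The enolate may be protonated by adventitious proton sources faster than it alkylates, or the cascade may stop after the radical addition, so that the ring is not closed. In the fallback the two bonds are made one after the other by known chemistry, starting from 4 and 8. These are coupled under the established aqueous protocol for tertiary cesium oxalates and butenolides (same iridium photocatalyst, DME/DMF, about 10 equiv H2O, blue LEDs, 60 °C), which should give the anti adduct as the chloroalkyl lactone F1, a mixture at the α-carbon. Treatment with KN(SiMe3)2 in THF/DMPU from −78 °C to room temperature then forms the lactone enolate, whose intramolecular alkylation can only give the cis-fused lactone and so rejoins the route at 10.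

Step 11. The tetrahedral alkoxide may collapse in the flask and expose the aldehyde to a second addition of the alkyllithium, or addition at the crowded carbonyl may be too slow. The fallback sets out from 10 and forms the C9–C11 bond by palladium catalysis after the C6 chain is in place. Opening of the lactone with Me2AlSEt (from AlMe3 and EtSH, CH2Cl2) should give, with loss of menthol, the thioester aldehyde F2. Wittig reaction with the acetonyl ylide gives the enone thioester F3. The iodo ester 13 is converted with zinc dust and LiCl in THF into the alkylzinc iodide F4, and Fukuyama coupling of F3 with it (PdCl2(PPh3)2, toluene/THF) gives the enone keto ester F5. Hydrogenation over Pd/C gives the diketo methyl ester F6, and LiOH in aqueous THF rejoins the route at acid 24, so that steps 9, 10, 13 and 14 are not needed.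

Step 12. Olefination of an aldehyde flanked by two fully substituted carbons may be slow, leaving time for epimerisation at C5 or for aldol closure of the 1,4-keto aldehyde. The fallback sets out from 19 and builds the enone by an aldol route under Lewis-acidic conditions. Mukaiyama aldol addition of 2-(trimethylsilyloxy)propene with BF3·OEt2 in CH2Cl2 at −78 °C should give, after aqueous work-up, the β-hydroxy ketone F7. Mesylation (MsCl, Et3N) to the mesylate F8 and elimination with DBU return to enone 20.

**Further compounds**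

F1 | step 6 | (4R,5S)-4-(5-chloro-2-methylpentan-2-yl)-3-methyl-5-{[(1S,2R,5S)-2-isopropyl-5-methylcyclohexyl]oxy}dihydrofuran-2(3H)-one (mixture at C3) | O=C1O[C@H](O[C@H]2C[C@@H](C)CC[C@@H]2C(C)C)[C@@H](C(C)(C)CCCCl)C1C
F2 | step 11 | S-ethyl (1R,2S)-2-formyl-1,3,3-trimethylcyclohexane-1-carbothioate | O=C[C@H]1C(C)(C)CCC[C@@]1(C)C(=O)SCC
F3 | step 11 | S-ethyl (1R,2S)-1,3,3-trimethyl-2-[(1E)-3-oxobut-1-en-1-yl]cyclohexane-1-carbothioate | CC(=O)/C=C/[C@H]1C(C)(C)CCC[C@@]1(C)C(=O)SCC
F4 | step 11 | [(3S)-5-methoxy-3-methyl-5-oxopentyl]zinc iodide | I[Zn]CC[C@@H](C)CC(=O)OC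
F5 | step 11 | methyl (3R)-3-methyl-6-oxo-6-{(1R,2S)-1,3,3-trimethyl-2-[(1E)-3-oxobut-1-en-1-yl]cyclohexyl}hexanoate | CC(=O)/C=C/[C@H]1C(C)(C)CCC[C@@]1(C)C(=O)CC[C@@H](C)CC(=O)OC
F6 | step 11 | methyl (3R)-3-methyl-6-oxo-6-[(1R,2S)-1,3,3-trimethyl-2-(3-oxobutyl)cyclohexyl]hexanoate | CC(=O)CC[C@H]1C(C)(C)CCC[C@@]1(C)C(=O)CC[C@@H](C)CC(=O)OC
F7 | step 12 | (4R)-6-(benzyloxy)-1-[(1R,2S)-2-(1-hydroxy-3-oxobutyl)-1,3,3-trimethylcyclohexyl]-4-methylhexan-1-one (carbinol epimers) | CC(=O)CC(O)[C@H]1C(C)(C)CCC[C@@]1(C)C(=O)CC[C@@H](C)CCOCc1ccccc1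
F8 | step 12 | 1-{(1S,2R)-2-[(4R)-6-(benzyloxy)-4-methylhexanoyl]-2,6,6-trimethylcyclohexyl}-3-oxobutyl methanesulfonate | CC(=O)CC(OS(C)(=O)=O)[C@H]1C(C)(C)CCC[C@@]1(C)C(=O)CC[C@@H](C)CCOCc1ccccc1
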